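**Retrosynthetic overview**

1. The strategy rests on the piperidine: C2' is a benzylic stereocentre bonded to N1', and N1' reaches C6' through the unfunctionalised chain C3'–C6'. Cutting C2'–N1' and N1'–C6' gives an aryl 4-chlorobutyl ketone and an NH2 donor, so an (S)-selective transaminase can set C2' and the new amine can close the ring on the chloride.
2. The ketone comes from 4-hydroxy-2,6-dimethoxybenzaldehyde by MOM protection, 4-chlorobutyl Grignard addition and oxidation. The two ortho-methoxy groups are equivalent, so no regiochemical question arises before ring C is built.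
3. Ring C follows the piperidine: C4–C4a by ortho-lithiation between OMe and OMOM with acetylation, C2–C3 by Claisen condensation with methyl benzoate, O1–C2 by acid cyclodehydration, which also removes the MOM group.
4. The MOM acetal on the para oxygen is inert in the enzyme buffer and directs the lithiation, so the acid-labile, trioxygenated benzylic C2'–N bond never meets hydrogenolysis or Friedel–Crafts conditions. The 7-OH is freed last by thiolate demethylation para to C4=O; the 5-OMe stays.
5. Ring order: benzene ring A (purchased) → piperidine (step 4) → pyranone ring C (step 8).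

Key step: step 4

Assumption: a panel of engineered (S)-selective amine transaminases with enlarged binding pockets is at hand and one member accepts the di-ortho-methoxy aryl ketone 6; the configuration of 9 is to be confirmed before it is carried on.

Step 1
Reactants: 1 4-hydroxy-2,6-dimethoxybenzaldehyde
Product: 2 2,6-dimethoxy-4-(methoxymethoxy)benzaldehyde
Conditions: NaH, MOMCl, DMF, 0 °C → rt
Reagents that add atoms: chloromethyl methyl ether, COCCl
Why: Williamson-type O-alkylation of the para-formyl phenoxide with a highly reactive α-chloro ether; the acetal formed tolerates organometallics, oxidants and aqueous base and later serves as an ortho-directing group.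

Step 2
Reactants: 2 2,6-dimethoxy-4-(methoxymethoxy)benzaldehyde; 3 1-bromo-4-chlorobutane
Product: 5 5-chloro-1-[2,6-dimethoxy-4-(methoxymethoxy)phenyl]pentan-1-ol (racemic), via 4-chlorobutylmagnesium bromide 4 (not isolated)
Conditions: Mg (I2 cat.), THF, rt; then 2, 0 °C → rt; H2O
Reagents that add atoms: none
Why: Grignard formation is chemoselective for C–Br over C–Cl and the reagent undergoes 1,2-addition to the aldehyde; the carbinol centre is formed racemic and is removed in step 3.

Step 3
Reactants: 5 5-chloro-1-[2,6-dimethoxy-4-(methoxymethoxy)phenyl]pentan-1-ol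
Product: 6 5-chloro-1-[2,6-dimethoxy-4-(methoxymethoxy)phenyl]pentan-1-one
Conditions: Dess–Martin periodinane, pyridine, CH2Cl2, 0 °C → rt
Reagents that add atoms: none
Why: Dess–Martin oxidation of a secondary benzylic alcohol runs under near-neutral, pyridine-buffered conditions that spare the ionisation-prone trioxygenated benzylic position, the MOM acetal and the primary chloride.

Step 4
Reactants: 6 5-chloro-1-[2,6-dimethoxy-4-(methoxymethoxy)phenyl]pentan-1-one; 7 isopropylamine
Product: 9 (2S)-2-[2,6-dimethoxy-4-(methoxymethoxy)phenyl]piperidine, via open-chain (1S)-amino chloride 8 (not isolated)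
Conditions: engineered (S)-selective amine transaminase (bulky-ketone variant), PLP (1 mM), iPrNH2 (1 M), buffer pH 8.5, DMSO (20% v/v), 37 °C, N2 sweep; then NaOH (pH 12), rt
Reagents that add atoms: none
Why: Isopropylamine converts the enzyme-bound pyridoxal phosphate into pyridoxamine phosphate with release of acetone; this condenses with the ketone of 6 to a ketimine, the active-site lysine relays a proton to the re face of the former carbonyl carbon, and hydrolysis releases the (S)-amine 8. The closest known reaction type is the transaminase-triggered aza-cyclisation of ω-chloro aryl ketones to 2-arylpyrrolidines and 2-arylpiperidines. The piperidine closes by 6-exo-tet SN2 attack of N1' of 8 on C6' with loss of chloride; this closure is irreversible and, together with the excess donor and acetone removal, pulls the transamination equilibrium forward. C2' is set by the protein alone: the aryl group occupies the large pocket and the chlorobutyl chain the enlarged small pocket, the arrangement that gives (S)-1-phenylethylamine, while the achiral ketone offers no bias of its own. The step needs amination to outrun direct SN2 attack of isopropylamine on the primary chloride and needs the enzyme to accept a ketone flanked by two ortho-methoxy groups; the first is secured by the low reactivity of an unactivated primary alkyl chloride at 37 °C, the second by the twisted, non-conjugated and therefore more readily aminated carbonyl together with the bulky-substrate enzyme variant.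

Step 5
Reactants: 9 (2S)-2-[2,6-dimethoxy-4-(methoxymethoxy)phenyl]piperidine
Product: 11 (2S)-2-[2,6-dimethoxy-4-(methoxymethoxy)phenyl]-1-methylpiperidine, via N-methylideneiminium ion 10 (not isolated)
Conditions: aq. HCHO, NaBH(OAc)3, ClCH2CH2Cl, rt; aq. NaHCO3
Reagents that add atoms: formaldehyde, C=O
Why: Reductive amination: formaldehyde condenses with the secondary amine to iminium ion 10, which triacetoxyborohydride reduces faster than formaldehyde; C2' is not involved and keeps its configuration.

Step 6
Reactants: 11 (2S)-2-[2,6-dimethoxy-4-(methoxymethoxy)phenyl]-1-methylpiperidine; 12 N-methoxy-N-methylacetamide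
Product: 15 1-{2,4-dimethoxy-6-(methoxymethoxy)-3-[(2S)-1-methylpiperidin-2-yl]phenyl}ethan-1-one, via aryllithium 13 (not isolated), via lithium hemiaminal 14 (not isolated)
Conditions: n-BuLi (1.3 equiv), TMEDA, THF, −78 → 0 °C; then 12, −78 → 0 °C; H2O
Reagents that add atoms: none
Why: Directed ortho-metalation: the ring C–H flanked by OMe and OMOM (C3 and C5 are equivalent by rotation about the aryl–C2' bond) is the most acidic and best-coordinated site, and aryllithium 13 undergoes acyl substitution on the Weinreb amide through chelated adduct 14, which cannot over-add and collapses to the ketone on work-up; the basic medium leaves the acid-labile benzylic C2'–N bond untouched.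

Step 7
Reactants: 15 1-{2,4-dimethoxy-6-(methoxymethoxy)-3-[(2S)-1-methylpiperidin-2-yl]phenyl}ethan-1-one; 16 methyl benzoate
Product: 17 1-{2,4-dimethoxy-6-(methoxymethoxy)-3-[(2S)-1-methylpiperidin-2-yl]phenyl}-3-phenylpropane-1,3-dione
Conditions: NaH, THF, 65 °C; then AcOH
Reagents that add atoms: none
Why: Crossed Claisen condensation of the methyl ketone enolate with a non-enolisable ester, driven to completion by deprotonation of the β-diketone product (the intermolecular counterpart of the Baker–Venkataraman diketone synthesis).

Step 8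
Reactants: 17 1-{2,4-dimethoxy-6-(methoxymethoxy)-3-[(2S)-1-methylpiperidin-2-yl]phenyl}-3-phenylpropane-1,3-dione
Product: 19 5,7-dimethoxy-6-[(2S)-1-methylpiperidin-2-yl]-2-phenyl-4H-chromen-4-one, via free phenol diketone 18 (not isolated)
Conditions: conc. HCl, MeOH, 50 °C; basic work-up
Reagents that add atoms: none
Why: Acidic methanolysis removes the MOM acetal, and the liberated phenol 18 adds to the benzoyl carbonyl and dehydrates (cyclodehydration of an o-hydroxyaryl β-diketone, the closing stage of the Baker–Venkataraman flavone synthesis); with the amine protonated and the ring now acylated, benzylic C–N ionisation is not expected at 50 °C, so C2' should be retained.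

Step 9
Reactants: 19 5,7-dimethoxy-6-[(2S)-1-methylpiperidin-2-yl]-2-phenyl-4H-chromen-4-one
Product: 20 7-hydroxy-5-methoxy-6-[(2S)-1-methylpiperidin-2-yl]-2-phenyl-4H-chromen-4-one
Conditions: NaSEt (3 equiv), DMF, 100 °C; then AcOH to pH 7, 0 °C
Reagents that add atoms: none
Why: Thiolate SN2 O-demethylation of an aryl methyl ether: the 7-OMe lies para to the C4 carbonyl, so its phenoxide (a vinylogous carboxylate) is the better leaving group and its methyl group is less shielded than that of the 5-OMe wedged between C4=O and C6, and the phenoxide formed shuts down a second demethylation.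

**Compound list**

1 | 4-hydroxy-2,6-dimethoxybenzaldehyde | COc1cc(O)cc(OC)c1C=O | starting material
2 | 2,6-dimethoxy-4-(methoxymethoxy)benzaldehyde | COCOc1cc(OC)c(C=O)c(OC)c1 | intermediate
3 | 1-bromo-4-chlorobutane | ClCCCCBr | starting material
4 | 4-chlorobutylmagnesium bromide | ClCCCC[Mg]Br | intermediate
5 | 5-chloro-1-[2,6-dimethoxy-4-(methoxymethoxy)phenyl]pentan-1-ol (racemic) | COCOc1cc(OC)c(C(O)CCCCCl)c(OC)c1 | intermediate
6 | 5-chloro-1-[2,6-dimethoxy-4-(methoxymethoxy)phenyl]pentan-1-one | COCOc1cc(OC)c(C(=O)CCCCCl)c(OC)c1 | intermediate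
7 | isopropylamine (propan-2-amine) | CC(C)N | starting material
8 | (1S)-5-chloro-1-[2,6-dimethoxy-4-(methoxymethoxy)phenyl]pentan-1-amine | COCOc1cc(OC)c([C@@H](N)CCCCCl)c(OC)c1 | intermediate
9 | (2S)-2-[2,6-dimethoxy-4-(methoxymethoxy)phenyl]piperidine | COCOc1cc(OC)c([C@@H]2CCCCN2)c(OC)c1 | intermediate
10 | (2S)-2-[2,6-dimethoxy-4-(methoxymethoxy)phenyl]-1-methylidenepiperidin-1-ium | COCOc1cc(OC)c([C@@H]2CCCC[N+]2=C)c(OC)c1 | intermediate
11 | (2S)-2-[2,6-dimethoxy-4-(methoxymethoxy)phenyl]-1-methylpiperidine | COCOc1cc(OC)c([C@@H]2CCCCN2C)c(OC)c1 | intermediate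
12 | N-methoxy-N-methylacetamide | CON(C)C(C)=O | starting material
13 | {2,4-dimethoxy-6-(methoxymethoxy)-3-[(2S)-1-methylpiperidin-2-yl]phenyl}lithium | COCOc1cc(OC)c([C@@H]2CCCCN2C)c(OC)c1[Li] | intermediate
14 | lithium 1-{2,4-dimethoxy-6-(methoxymethoxy)-3-[(2S)-1-methylpiperidin-2-yl]phenyl}-1-[methoxy(methyl)amino]ethan-1-olate (hemiaminal carbon unassigned) | COCOc1cc(OC)c([C@@H]2CCCCN2C)c(OC)c1C(C)(O[Li])N(C)OC | intermediate
15 | 1-{2,4-dimethoxy-6-(methoxymethoxy)-3-[(2S)-1-methylpiperidin-2-yl]phenyl}ethan-1-one | COCOc1cc(OC)c([C@@H]2CCCCN2C)c(OC)c1C(C)=O | intermediate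
16 | methyl benzoate | COC(=O)c1ccccc1 | starting material
17 | 1-{2,4-dimethoxy-6-(methoxymethoxy)-3-[(2S)-1-methylpiperidin-2-yl]phenyl}-3-phenylpropane-1,3-dione | COCOc1cc(OC)c([C@@H]2CCCCN2C)c(OC)c1C(=O)CC(=O)c1ccccc1 | intermediate
18 | 1-{6-hydroxy-2,4-dimethoxy-3-[(2S)-1-methylpiperidin-2-yl]phenyl}-3-phenylpropane-1,3-dione | Oc1cc(OC)c([C@@H]2CCCCN2C)c(OC)c1C(=O)CC(=O)c1ccccc1 | intermediate
19 | 5,7-dimethoxy-6-[(2S)-1-methylpiperidin-2-yl]-2-phenyl-4H-chromen-4-one | COc1c([C@@H]2CCCCN2C)c(OC)cc2oc(-c3ccccc3)cc(=O)c12 | intermediate
20 | 7-hydroxy-5-methoxy-6-[(2S)-1-methylpiperidin-2-yl]-2-phenyl-4H-chromen-4-one | COc1c([C@@H]2CCCCN2C)c(O)cc2oc(-c3ccccc3)cc(=O)c12 | target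

**Step count**

Total steps: 9. Longest linear sequence: 9 steps (1 → 20).

**Steps most likely to fail**

1. Step 4. The enzyme may not bind a ketone flanked by two ortho-methoxy groups, so that no turnover occurs. It may also bind it with aryl group and chain exchanged between the pockets, which would erode or invert the stereochemical outcome, and slow turnover would give isopropylamine time to displace the chloride. Fallback, setting out from 6: chloride is displaced with NaN3 (DMF, 60 °C) to give 5-azido-1-[2,6-dimethoxy-4-(methoxymethoxy)phenyl]pentan-1-one F1. A Staudinger/intramolecular aza-Wittig reaction (PPh3, toluene, 80 °C) should close this to the cyclic imine 6-[2,6-dimethoxy-4-(methoxymethoxy)phenyl]-2,3,4,5-tetrahydropyridine F2. F2 is then reduced by iridium-catalysed asymmetric hydrogenation (chiral bisphosphine of the antipode that delivers the (S)-amine, I2 additive, H2), with the enantiomeric purity raised if necessary by crystallisation of a diaroyl tartrate salt. The fallback returns to the route at 9.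

2. Step 9. Discrimination between the two methyl ethers may be incomplete, or the thiolate may add to C2 of the pyranone and open ring C. The product also carries a phenol ortho to the benzylic amine, so it is worked up near neutral pH without heating to avoid reversible amine elimination to an ortho-quinone methide. Fallback, setting out from 19: both methyl ethers are cleaved with BBr3 (CH2Cl2, −78 °C → rt) to give 5,7-dihydroxy-6-[(2S)-1-methylpiperidin-2-yl]-2-phenyl-4H-chromen-4-one F3. The non-chelated 7-OH is silylated selectively (TIPSCl, imidazole, DMF) to give 5-hydroxy-6-[(2S)-1-methylpiperidin-2-yl]-2-phenyl-7-[(triisopropylsilyl)oxy]-4H-chromen-4-one F4. The chelated 5-OH is methylated under Mitsunobu conditions (MeOH, PPh3, DIAD, THF), in which the phenoxide rather than the hindered tertiary amine should capture the methoxyphosphonium ion, to give 5-methoxy-6-[(2S)-1-methylpiperidin-2-yl]-2-phenyl-7-[(triisopropylsilyl)oxy]-4H-chromen-4-one F5. Desilylation (TBAF, AcOH, THF, 0 °C) then arrives at 20.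

3. Step 6. The hindered aryllithium may take a proton from the acetamide instead of undergoing acyl substitution, returning 11, or lithiation may be incomplete. Fallback, setting out from 11 through the same aryllithium 13: the anion is trapped with the non-enolisable electrophile DMF to give 2,4-dimethoxy-6-(methoxymethoxy)-3-[(2S)-1-methylpiperidin-2-yl]benzaldehyde F6. Addition of MeMgBr (THF, 0 °C) gives 1-{2,4-dimethoxy-6-(methoxymethoxy)-3-[(2S)-1-methylpiperidin-2-yl]phenyl}ethan-1-ol F7 as a mixture of carbinol epimers. Oxidation (Dess–Martin periodinane, pyridine, CH2Cl2) rejoins the route at 15.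

**Further compounds**

F1 | step 4 | 5-azido-1-[2,6-dimethoxy-4-(methoxymethoxy)phenyl]pentan-1-one | COCOc1cc(OC)c(C(=O)CCCCN=[N+]=[N-])c(OC)c1
F2 | step 4 | 6-[2,6-dimethoxy-4-(methoxymethoxy)phenyl]-2,3,4,5-tetrahydropyridine | COCOc1cc(OC)c(C2=NCCCC2)c(OC)c1
F3 | step 9 | 5,7-dihydroxy-6-[(2S)-1-methylpiperidin-2-yl]-2-phenyl-4H-chromen-4-one | Oc1c([C@@H]2CCCCN2C)c(O)cc2oc(-c3ccccc3)cc(=O)c12
F4 | step 9 | 5-hydroxy-6-[(2S)-1-methylpiperidin-2-yl]-2-phenyl-7-[(triisopropylsilyl)oxy]-4H-chromen-4-one | Oc1c([C@@H]2CCCCN2C)c(O[Si](C(C)C)(C(C)C)C(C)C)cc2oc(-c3ccccc3)cc(=O)c12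
F5 | step 9 | 5-methoxy-6-[(2S)-1-methylpiperidin-2-yl]-2-phenyl-7-[(triisopropylsilyl)oxy]-4H-chromen-4-one | COc1c([C@@H]2CCCCN2C)c(O[Si](C(C)C)(C(C)C)C(C)C)cc2oc(-c3ccccc3)cc(=O)c12
F6 | step 6 | 2,4-dimethoxy-6-(methoxymethoxy)-3-[(2S)-1-methylpiperidin-2-yl]benzaldehyde | COCOc1cc(OC)c([C@@H]2CCCCN2C)c(OC)c1C=O
F7 | step 6 | 1-{2,4-dimethoxy-6-(methoxymethoxy)-3-[(2S)-1-methylpiperidin-2-yl]phenyl}ethan-1-ol (both carbinol epimers) | COCOc1cc(OC)c([C@@H]2CCCCN2C)c(OC)c1C(C)O
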